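## The problem

Compound 15 is a trans-2,3-diaryl-2,3-dihydrobenzofuran whose benzo ring is a 5-alkylresorcinol: O1 sits on C7a, a free hydroxyl on C4 and a 2-(4-hydroxyphenyl)ethyl chain on C6. The ring-fusion carbon C3a, which carries C3, therefore lies between two oxygen-bearing carbons. Any plan that joins C3 to a finished resorcinol must bond at this most crowded position and must tell two oxygens apart. The stereocentres C2 and C3 are adjacent and both S (trans). C3 is a diarylmethine with no simple way to epimerize, whereas C2 is a benzylic ether para to an oxygen and ionizes easily. C3 can therefore correct C2, since trans is the more stable arrangement, but C2 cannot correct C3, so the absolute configuration has to be secured at C3. The five phenols must stay masked until the end, and the O1–C2 bond is the weak point towards protic and Lewis acids. The feature that opens the chosen route is that the six benzo carbons fall into three two-carbon units, C7a–C7, C6–C5 and C4–C3a, of which the first and third are already joined by the three-atom bridge O1–C2–C3. This is a 1,6-diyne with one ynol ether alkyne, plus a terminal alkyne that carries the side chain.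

## Retrosynthesis

**15 to 13.** The C4–O bond and the four O–H bonds of the other rings are cut first, leading to tetramethyl ether 13 with trimethylsilyl on C4. Silicon is preferred to a protected oxygen or a boronate at this position because a silylalkyne survives every base and organometallic reagent used earlier and its bulk is needed for regiocontrol in the ring-forming step. Methyl ethers are kept because the boron reagent that exchanges silicon also cleaves them. The forward step must achieve ipso substitution at C4 faster than protodesilylation and must leave the O1–C2 bond, or at least C3, intact.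

**13 to 10 and 12.** The bonds C3a–C7a, C4–C5 and C6–C7 are cut, which opens the benzene ring and the dihydrofuran ring together. The neighbouring cuts, C3–C3a to a preformed resorcinol or O1–C7a by aryl ether formation, both need a differentiated, fully substituted resorcinol and a bond to its hindered centre. The [2+2+2] cut makes the arene with O1, silicon and the side chain already in place. The precursors are an acyclic diyne 10 that holds both stereocentres and the simple alkyne 12. The forward reaction must be regioselective (side chain meta to silicon) and mild enough for an ynol ether.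

**10 to 7, and 12 to 11.** The O–C(sp) bond of 10 is cut, leading through lithium alkynyl ether 9 and dichlorovinyl ether 8 to homopropargylic alcohol 7. This is the standard way to an ethynyl ether and leaves the carbon skeleton untouched. The forward steps must not disturb the C–H that is both benzylic and propargylic. Alkyne 12 is traced to aldehyde 11 by one-carbon homologation.

**7 to 4 and 5.** The C2–C3 bond (target numbering) is cut between a propargylic and a carbinol carbon. Against an aldol-type construction, this cut delivers the alcohol, the silylalkyne and both stereocentres in one step from an achiral aldehyde 5 and a propargylic mesylate 4, through allenylzinc 6. The forward reaction must transfer the chirality of 4 to C3 and give the anti diastereomer, which corresponds to the trans ring.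

**4 to 3, and 3 to 1 and 2.** The mesylate comes from alcohol 3, and 3 from aldehyde 1 and alkyne 2 by cutting the carbinol–alkyne bond. A catalytic asymmetric alkynylation is chosen over an ynone reduction because aryl and alkynyl groups are poorly distinguished by transfer hydrogenation catalysts. The forward reaction must give the R carbinol.

## Roads not taken

**Alternative 1:** The cut is at C2–aryl and C3–C3a, with no ring formed. The ate complex of styrylboronate A2 and 4-methoxyphenyllithium A4 would react with aryl triflate A3 under a palladium catalyst carrying a chiral ferrocenyl diphosphine. The anisyl group migrates from boron to C2 while the resorcinol ring is delivered to C3, giving boronate A1.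
- Merits: three simple pieces meet in one catalytic enantioselective step, all ring oxygens are present from the start, there is no labile ynol ether, and anti addition across the (E)-alkene fixes the relative configuration.
- Weak points: conjunctive coupling works best with unsubstituted vinylboron ate complexes. Here the alkene is β-aryl-substituted and the electrophile has two ortho methoxy groups and must be placed on a secondary benzylic carbon, so slow reductive elimination and β-hydride loss to a stilbene are likely. After A1, the C–B bond must be oxidized, one ortho methyl ether cleaved and O1–C2 closed. That closure passes through the 4-methoxybenzylic cation, so the catalyst-made C2 centre is erased and re-set from C3.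
- Comparison: this road is better in convergence and in robustness of intermediates, and it needs no silicon-to-oxygen exchange. The chosen plan sets against it that C3a is formed as part of a new ring, not by forcing a doubly ortho-substituted aryl onto a crowded carbon, and that O1–C2 is carried with its configuration from an early step. The step counts are similar.

**Alternative 2:** The cut is at C5–C6 and C3a–C4. Ynone A6, which already holds C2 and C3, would take up dimethyl malonate A7 under methoxide at the alkyne carbon that becomes C6. The ketone α-carbon (C3a) would then condense on one ester and close the benzene ring as resorcylate A5.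
- Merits: this is a known base-mediated benzannulation, both ring oxygens are born as free phenols in the right places, the ketone can enolize on one side only, and once the ester is removed the resorcinol is symmetrical, so either hydroxyl closes the same furan.
- Weak points: A6 is an acyclic ketone with two stereocentres β and γ to the carbonyl and needs its own asymmetric synthesis of several steps. Methoxide must spare the ynone from double addition. After A5 come ester hydrolysis and decarboxylation, silyl removal, ring closure and demethylation, four operations where the chosen plan has one.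
- Comparison: the key step here is better precedented than the ruthenium step and needs no masked hydroxyl. The chosen plan sets against it that one step closes both rings under neutral conditions, that no carbon has to be removed again, and that the sequence is about four steps shorter.

**Alternative 3:** The cut is at C2–C3. Diazo ester A9, a symmetrical bis(4-methoxybenzyl) ether, would give with a chiral dirhodium tetracarboxylate a carbene at C3 that inserts into one benzylic C–H bond and closes the dihydrofuran ring as the cis ester A8.
- Merits: enantioselective C–H insertion of aryldiazoacetates into benzylic ethers is established for this ring type, the catalyst sets C2, either ether arm gives the same product, and the C4 oxygen is present as an easily removed benzyl-type ether.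
- Weak points: C3 of A8 carries a methoxycarbonyl group where the target has the 3,5-dihydroxyphenyl ring. Exchanging carboxyl for aryl (saponification, activation, decarboxylative arylation) goes through a C3 radical, so the C3 configuration from the insertion is discarded and trans must come from C2. That is the wrong direction of control, because C2 is the centre that ionizes.
- Comparison: the ring-forming step is more secure than the chosen one and its enantioselectivity is catalytic. The chosen plan has both aryl groups and both stereocentres in place before any ring is made and leaves no hard C–C bond for the end. The alternative needs at least three further steps to install the aryl ring.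

Key step: step 7

Remark: the sense of induction in step 1 (Si-face addition with the (S,S)-ligand) is assigned by analogy with other aryl aldehydes; should it prove opposite, the (R,R)-ligand is used and nothing else changes.

## Route

Step 1
Reactants: 1 3,5-dimethoxybenzaldehyde; 2 trimethylsilylacetylene
Product: 3 (R)-1-(3,5-dimethoxyphenyl)-3-(trimethylsilyl)prop-2-yn-1-ol
Conditions: 2 (3 equiv), Me2Zn (3 equiv), (S,S)-ProPhenol (10 mol%), Ph3P=O (20 mol%), toluene, 0 °C; then 1, 4 °C; aq NH4Cl
Reagents that add atoms: none
Why: Catalytic enantioselective alkynylzinc addition (Zn-ProPhenol alkynylation), for which aryl aldehydes and silylacetylenes are established partners. The dinuclear zinc complex of the (S,S)-ligand is expected to deliver the alkynyl group to the Si face of 1, which sets the R carbinol centre.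

Step 2
Reactants: 3 (R)-1-(3,5-dimethoxyphenyl)-3-(trimethylsilyl)prop-2-yn-1-ol
Product: 4 (R)-1-(3,5-dimethoxyphenyl)-3-(trimethylsilyl)prop-2-yn-1-yl methanesulfonate
Conditions: MsCl (1.3 equiv), Et3N (1.6 equiv), CH2Cl2, −78 °C; cold aqueous work-up; used crude at once
Reagents that add atoms: methanesulfonyl chloride, CS(=O)(=O)Cl
Why: O-Sulfonylation of a secondary alcohol with retention, since the C–O bond is not touched. The two meta methoxy groups do not stabilize a benzylic cation, so the mesylate should survive a cold work-up.

Step 3
Reactants: 4 (R)-1-(3,5-dimethoxyphenyl)-3-(trimethylsilyl)prop-2-yn-1-yl methanesulfonate; 5 4-methoxybenzaldehyde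
Product: 7 (1S,2S)-2-(3,5-dimethoxyphenyl)-1-(4-methoxyphenyl)-4-(trimethylsilyl)but-3-yn-1-ol, via allenyl(ethyl)zinc 6 (not isolated)
Conditions: Pd(OAc)2 (5 mol%), PPh3 (5 mol%), Et2Zn (3 equiv), THF, −78 → −20 °C; aq NH4Cl
Reagents that add atoms: none
Why: Marshall propargylation: zerovalent palladium displaces the mesylate anti (SN2') to an allenylpalladium, Et2Zn transmetalates it to allenylzinc 6, and 6 adds to 5 through a cyclic SE2' transition state on the face that carries zinc. The net inversion at the propargylic carbon should turn R in 4 into S at C2 of 7 (C3 of the target). The cyclic transition state, with the anisyl group turned away from the dimethoxyphenyl group, should give the anti carbinol, S at C1 (C2 of the target).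

Step 4
Reactants: 7 (1S,2S)-2-(3,5-dimethoxyphenyl)-1-(4-methoxyphenyl)-4-(trimethylsilyl)but-3-yn-1-ol
Product: 8 1-[(1S,2S)-1-{[(E)-1,2-dichloroethenyl]oxy}-2-(3,5-dimethoxyphenyl)-4-(trimethylsilyl)but-3-yn-1-yl]-4-methoxybenzene
Conditions: KH (1.3 equiv), THF, 0 °C; Cl2C=CHCl (1.2 equiv), −40 °C → rt
Reagents that add atoms: trichloroethylene, ClC=C(Cl)Cl
Why: The potassium alkoxide adds to dichloroacetylene, generated in situ from trichloroethylene by the same base, and protonation gives the (E)-1,2-dichlorovinyl ether; this is the standard entry to ynol ethers of secondary alcohols. Neither stereocentre is touched.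

Step 5
Reactants: 8 1-[(1S,2S)-1-{[(E)-1,2-dichloroethenyl]oxy}-2-(3,5-dimethoxyphenyl)-4-(trimethylsilyl)but-3-yn-1-yl]-4-methoxybenzene
Product: 10 1-[(1S,2S)-2-(3,5-dimethoxyphenyl)-1-(ethynyloxy)-4-(trimethylsilyl)but-3-yn-1-yl]-4-methoxybenzene, via lithium alkynyl ether 9 (not isolated)
Conditions: n-BuLi (2.2 equiv), THF, −78 °C; MeOH, −78 °C; cold pH 7 buffer; used without storage
Reagents that add atoms: none
Why: Dehydrohalogenation route to terminal ynol ethers: n-BuLi removes the vinylic proton, LiCl is lost and chlorine–lithium exchange gives 9, which methanol protonates at −78 °C. Low temperature and exact stoichiometry protect the acidic propargylic C–H and the thermally labile product.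

Step 6
Reactants: 11 3-(4-methoxyphenyl)propanal
Product: 12 4-(4-methoxyphenyl)but-1-yne
Conditions: MeC(O)C(N2)P(O)(OMe)2 (1.3 equiv), K2CO3 (2 equiv), MeOH, 0 °C → rt
Reagents that add atoms: dimethyl (1-diazo-2-oxopropyl)phosphonate, CC(=O)C(=[N+]=[N-])P(=O)(OC)OC
Why: Seyferth–Gilbert homologation in the Ohira–Bestmann variant: methanolysis frees the diazomethylphosphonate anion, which olefinates the aldehyde, and loss of N2 with 1,2-hydride shift gives the terminal alkyne. The mild carbonate base suits an enolizable aldehyde.

Step 7
Reactants: 10 1-[(1S,2S)-2-(3,5-dimethoxyphenyl)-1-(ethynyloxy)-4-(trimethylsilyl)but-3-yn-1-yl]-4-methoxybenzene; 12 4-(4-methoxyphenyl)but-1-yne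
Product: 13 [(2S,3S)-3-(3,5-dimethoxyphenyl)-2-(4-methoxyphenyl)-6-[2-(4-methoxyphenyl)ethyl]-2,3-dihydro-1-benzofuran-4-yl]trimethylsilane
Conditions: Cp*RuCl(cod) (10 mol%), 12 (4 equiv), ClCH2CH2Cl, 0 → 20 °C; 10 added slowly
Reagents that add atoms: none
Why: Proposed new method: oxidative coupling of the two tethered alkynes of 10 at the Cp*RuCl fragment should give a ruthenacycle (a ruthenacyclopentadiene with carbene character at both α-carbons) that takes up 12 and reductively eliminates the arene; the closest known reaction type is the Cp*RuCl(cod)-catalysed [2+2+2] cycloaddition of unsymmetrical 1,6-diynes with terminal alkynes, with ynamide-tethered diynes and alkynyl ethers as the nearest heteroatom-substituted cases. The dihydrofuran ring closes in the oxidative coupling, which joins the two inner alkyne carbons (C3a–C7a) across the three-atom O1–C2–C3 tether and leaves ruthenium on C7 and C4. The benzene ring closes by insertion of 12 into the unhindered Ru–C7 bond (C6–C7) and reductive elimination (C4–C5). No stereocentre is formed; C2 and C3 lie outside the reacting π-systems and are carried through unchanged. The selectivity needed is regiochemical, side chain on C6 and not on C5, and the trimethylsilyl group secures it: 12 enters at the ruthenium–carbon bond remote from silicon with its substituted carbon bonding to C7, the known meta preference of this catalyst. Cross- over homo-cycloaddition is secured by adding 10 slowly to an excess of 12. The neutral catalyst and a temperature at or below 20 °C are chosen because 10 can lose ketene by retro-ene fragmentation or ionize at its 4-methoxybenzylic C–O bond.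

Step 8
Reactants: 13 [(2S,3S)-3-(3,5-dimethoxyphenyl)-2-(4-methoxyphenyl)-6-[2-(4-methoxyphenyl)ethyl]-2,3-dihydro-1-benzofuran-4-yl]trimethylsilane
Product: 15 5-[(2S,3S)-4-hydroxy-2-(4-hydroxyphenyl)-6-[2-(4-hydroxyphenyl)ethyl]-2,3-dihydro-1-benzofuran-3-yl]benzene-1,3-diol, via arylboronic acid 14 (not isolated)
Conditions: BBr3 (12 equiv), 2,6-di-tert-butylpyridine (0.2 equiv), CH2Cl2, −78 → 20 °C; MeOH–H2O, 0 °C; NaBO3·4H2O, THF–H2O, 20 °C
Reagents that add atoms: sodium perborate tetrahydrate (NaBO3·4H2O), [Na+].[Na+].O[B-]1(O)OO[B-](O)(O)OO1.O.O.O.O.O.O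
Why: BBr3 exchanges the aryl–silicon bond for an aryl–boron bond (ipso-borodesilylation through a β-silyl-stabilized arenium ion) and cleaves the four aryl methyl ethers; hydrolysis gives boronic acid 14, whose C–B bond NaBO3 oxidizes to C–OH by 1,2-aryl shift with retention of position. C3 is a diarylmethine that cannot epimerize, so any reversible opening of O1–C2 by the Lewis acid should reclose under its control to the trans ring.

## Compound list

1 | 3,5-dimethoxybenzaldehyde | COc1cc(C=O)cc(OC)c1 | starting material
2 | trimethylsilylacetylene | C#C[Si](C)(C)C | starting material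
3 | (R)-1-(3,5-dimethoxyphenyl)-3-(trimethylsilyl)prop-2-yn-1-ol | O[C@@H](C#C[Si](C)(C)C)c1cc(OC)cc(OC)c1 | intermediate
4 | (R)-1-(3,5-dimethoxyphenyl)-3-(trimethylsilyl)prop-2-yn-1-yl methanesulfonate | CS(=O)(=O)O[C@@H](C#C[Si](C)(C)C)c1cc(OC)cc(OC)c1 | intermediate
5 | 4-methoxybenzaldehyde | COc1ccc(C=O)cc1 | starting material
6 | ethyl[(Sa)-3-(3,5-dimethoxyphenyl)-1-(trimethylsilyl)propa-1,2-dien-1-yl]zinc | [H]C(c1cc(OC)cc(OC)c1)=[C@@]=C([Zn]CC)[Si](C)(C)C | intermediate (not isolated)
7 | (1S,2S)-2-(3,5-dimethoxyphenyl)-1-(4-methoxyphenyl)-4-(trimethylsilyl)but-3-yn-1-ol (anti) | O[C@H](c1ccc(OC)cc1)[C@H](C#C[Si](C)(C)C)c1cc(OC)cc(OC)c1 | intermediate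
8 | 1-[(1S,2S)-1-{[(E)-1,2-dichloroethenyl]oxy}-2-(3,5-dimethoxyphenyl)-4-(trimethylsilyl)but-3-yn-1-yl]-4-methoxybenzene | Cl/C=C(/Cl)O[C@H](c1ccc(OC)cc1)[C@H](C#C[Si](C)(C)C)c1cc(OC)cc(OC)c1 | intermediate
9 | ({[(1S,2S)-2-(3,5-dimethoxyphenyl)-1-(4-methoxyphenyl)-4-(trimethylsilyl)but-3-yn-1-yl]oxy}ethynyl)lithium | [Li]C#CO[C@H](c1ccc(OC)cc1)[C@H](C#C[Si](C)(C)C)c1cc(OC)cc(OC)c1 | intermediate (not isolated)
10 | 1-[(1S,2S)-2-(3,5-dimethoxyphenyl)-1-(ethynyloxy)-4-(trimethylsilyl)but-3-yn-1-yl]-4-methoxybenzene | C#CO[C@H](c1ccc(OC)cc1)[C@H](C#C[Si](C)(C)C)c1cc(OC)cc(OC)c1 | intermediate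
11 | 3-(4-methoxyphenyl)propanal | COc1ccc(CCC=O)cc1 | starting material
12 | 4-(4-methoxyphenyl)but-1-yne | C#CCCc1ccc(OC)cc1 | intermediate
13 | [(2S,3S)-3-(3,5-dimethoxyphenyl)-2-(4-methoxyphenyl)-6-[2-(4-methoxyphenyl)ethyl]-2,3-dihydro-1-benzofuran-4-yl]trimethylsilane (trans) | COc1ccc(CCc2cc([Si](C)(C)C)c3c(c2)O[C@H](c2ccc(OC)cc2)[C@H]3c2cc(OC)cc(OC)c2)cc1 | intermediate
14 | [(2S,3S)-3-(3,5-dihydroxyphenyl)-2-(4-hydroxyphenyl)-6-[2-(4-hydroxyphenyl)ethyl]-2,3-dihydro-1-benzofuran-4-yl]boronic acid | Oc1ccc(CCc2cc(B(O)O)c3c(c2)O[C@H](c2ccc(O)cc2)[C@H]3c2cc(O)cc(O)c2)cc1 | intermediate (not isolated)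
15 | 5-[(2S,3S)-4-hydroxy-2-(4-hydroxyphenyl)-6-[2-(4-hydroxyphenyl)ethyl]-2,3-dihydro-1-benzofuran-3-yl]benzene-1,3-diol | Oc1ccc(CCc2cc(O)c3c(c2)O[C@H](c2ccc(O)cc2)[C@H]3c2cc(O)cc(O)c2)cc1 | target

## Step count and least certain steps

Total: 8 steps. Longest linear sequence: 7 steps (1, 2, 3, 4, 5, 7, 8, from aldehyde 1); step 6 is a one-step side branch.

**Step 7 (key step, new method).** The most likely failure is loss of diyne 10 before it cyclizes: retro-ene fragmentation to ketene, ionization of the 4-methoxybenzylic C–O bond, or diversion of the terminal ynol ether into a ruthenium vinylidene. A second risk is insertion of 12 in the reverse orientation if the silyl group steers less well next to the C3 aryl group.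
Fallback with known chemistry (temporary silicon tether, no ynol ether): it sets out from alcohol 7, which is silylated with chloro(ethynyl)diisopropylsilane (from i-Pr2SiCl2 and HC≡CMgBr; imidazole, DMF) to the ethynyl(diisopropyl)silyl ether F1. F1 and 12 undergo the Cp*RuCl(cod)-catalysed [2+2+2] cycloaddition of an ordinary silicon-tethered diyne to the dihydro-2,1-benzoxasiline F2. Tamao–Fleming oxidation (H2O2, KF, KHCO3, THF–MeOH) converts the aryl–silicon bond into the C7a phenol and frees the benzylic alcohol, giving the phenol alcohol F3. A catalytic amount of TsOH in CH2Cl2 at 0 °C closes O1–C2 through the 4-methoxybenzylic cation, trans to the C3 aryl group, and the route is rejoined at 13.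

**Step 4 (and the base treatment in step 5).** The potassium alkoxide of 7 has a neighbouring C–H that is both benzylic and propargylic. Base-induced propargyl-to-allene isomerization, epimerization at that carbon, or retro-addition to 5 may compete with O-vinylation.
Fallback: from 7, formylation under non-basic conditions (HCO2H, DCC, DMAP) gives the formate F4. Dichloromethylenation of the formyl group (PPh3, CCl4, THF, 60 °C; Corey–Fuchs-type olefination of a formate) gives the 2,2-dichlorovinyl ether F5. n-BuLi at −78 °C and a methanol quench return the route at 10 without an alkoxide of 7 ever being formed.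

**Step 3 (with step 2).** Enantiopurity may be lost by ionization of the benzylic propargylic mesylate 4 or by equilibration of the allenylpalladium. The anti preference may also be weaker with an aromatic aldehyde than with branched aliphatic ones.
Fallback: from 3, ClCO2Me and pyridine give the methyl carbonate F6. Copper-catalysed anti-SN2' borylation (B2pin2, CuOt-Bu, Xantphos, THF) gives the configurationally stable allenylboronate F7. Thermal allenylboration of 5 through a closed six-membered transition state (toluene, 20–50 °C) returns the route at 7 with the same sense of chirality transfer.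

**Step 8.** Protodesilylation at C4 may outrun boron–silicon exchange if HBr builds up. Opening of O1–C2 by the Lewis acid may give the C2 epimer or oligomers before all four ethers are cleaved.
Fallback (the two cleavages are separated): from 13, BCl3 (CH2Cl2, −78 → 0 °C), which exchanges silicon but spares methyl ethers, followed by pinacol and Et3N gives the pinacol boronate F8. NaBO3·4H2O oxidizes it to the C4 phenol F9. Iodide-assisted demethylation (BCl3, n-Bu4NI, CH2Cl2, −78 → 0 °C) returns the route at 15.

**Step 1.** Enantioselectivity with the silylacetylene may be insufficient, or the sense of induction may be opposite to the one assumed.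
Fallback: from 1 and 2, LiC≡CSiMe3 (from 2 and n-BuLi, THF, −78 °C) gives the racemic alcohol F10. MnO2 in CH2Cl2 gives the ynone F11. Midland reduction with (R)-Alpine-Borane, which treats the alkynyl group as the small substituent, should return the R carbinol 3.

## Further compounds

F1 | step 7 | {[(1S,2S)-2-(3,5-dimethoxyphenyl)-1-(4-methoxyphenyl)-4-(trimethylsilyl)but-3-yn-1-yl]oxy}(ethynyl)di(propan-2-yl)silane | C#C[Si](C(C)C)(C(C)C)O[C@H](c1ccc(OC)cc1)[C@H](C#C[Si](C)(C)C)c1cc(OC)cc(OC)c1
F2 | step 7 | (3S,4S)-4-(3,5-dimethoxyphenyl)-3-(4-methoxyphenyl)-7-[2-(4-methoxyphenyl)ethyl]-1,1-di(propan-2-yl)-5-(trimethylsilyl)-3,4-dihydro-1H-2,1-benzoxasiline | COc1ccc(CCc2cc([Si](C)(C)C)c3c(c2)[Si](C(C)C)(C(C)C)O[C@H](c2ccc(OC)cc2)[C@H]3c2cc(OC)cc(OC)c2)cc1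
F3 | step 7 | (1S,2S)-2-(3,5-dimethoxyphenyl)-2-{2-hydroxy-4-[2-(4-methoxyphenyl)ethyl]-6-(trimethylsilyl)phenyl}-1-(4-methoxyphenyl)ethan-1-ol | O[C@H](c1ccc(OC)cc1)[C@H](c1c(O)cc(CCc2ccc(OC)cc2)cc1[Si](C)(C)C)c1cc(OC)cc(OC)c1
F4 | step 4 | (1S,2S)-2-(3,5-dimethoxyphenyl)-1-(4-methoxyphenyl)-4-(trimethylsilyl)but-3-yn-1-yl formate | O=CO[C@H](c1ccc(OC)cc1)[C@H](C#C[Si](C)(C)C)c1cc(OC)cc(OC)c1
F5 | step 4 | 1-[(1S,2S)-1-[(2,2-dichloroethenyl)oxy]-2-(3,5-dimethoxyphenyl)-4-(trimethylsilyl)but-3-yn-1-yl]-4-methoxybenzene | ClC(Cl)=CO[C@H](c1ccc(OC)cc1)[C@H](C#C[Si](C)(C)C)c1cc(OC)cc(OC)c1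
F6 | step 3 | (R)-1-(3,5-dimethoxyphenyl)-3-(trimethylsilyl)prop-2-yn-1-yl methyl carbonate | COC(=O)O[C@@H](C#C[Si](C)(C)C)c1cc(OC)cc(OC)c1
F7 | step 3 | 2-[(Ra)-3-(3,5-dimethoxyphenyl)-1-(trimethylsilyl)propa-1,2-dien-1-yl]-4,4,5,5-tetramethyl-1,3,2-dioxaborolane | [H]C(c1cc(OC)cc(OC)c1)=[C@@]=C(B1OC(C)(C)C(C)(C)O1)[Si](C)(C)C
F8 | step 8 | 2-[(2S,3S)-3-(3,5-dimethoxyphenyl)-2-(4-methoxyphenyl)-6-[2-(4-methoxyphenyl)ethyl]-2,3-dihydro-1-benzofuran-4-yl]-4,4,5,5-tetramethyl-1,3,2-dioxaborolane | COc1ccc(CCc2cc(B4OC(C)(C)C(C)(C)O4)c3c(c2)O[C@H](c2ccc(OC)cc2)[C@H]3c2cc(OC)cc(OC)c2)cc1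
F9 | step 8 | (2S,3S)-3-(3,5-dimethoxyphenyl)-2-(4-methoxyphenyl)-6-[2-(4-methoxyphenyl)ethyl]-2,3-dihydro-1-benzofuran-4-ol | COc1ccc(CCc2cc(O)c3c(c2)O[C@H](c2ccc(OC)cc2)[C@H]3c2cc(OC)cc(OC)c2)cc1
F10 | step 1 | (±)-1-(3,5-dimethoxyphenyl)-3-(trimethylsilyl)prop-2-yn-1-ol | OC(C#C[Si](C)(C)C)c1cc(OC)cc(OC)c1
F11 | step 1 | 1-(3,5-dimethoxyphenyl)-3-(trimethylsilyl)prop-2-yn-1-one | COc1cc(cc(OC)c1)C(=O)C#C[Si](C)(C)C
A1 | alternative 1 | 2-[(1S,2S)-2-{2,6-dimethoxy-4-[2-(4-methoxyphenyl)ethyl]phenyl}-2-(3,5-dimethoxyphenyl)-1-(4-methoxyphenyl)ethyl]-4,4,5,5-tetramethyl-1,3,2-dioxaborolane | COc1ccc(CCc2cc(OC)c(c(OC)c2)[C@@H]([C@H](B3OC(C)(C)C(C)(C)O3)c2ccc(OC)cc2)c2cc(OC)cc(OC)c2)cc1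
A2 | alternative 1 | 2-[(E)-2-(3,5-dimethoxyphenyl)ethenyl]-4,4,5,5-tetramethyl-1,3,2-dioxaborolane | COc1cc(/C=C/B2OC(C)(C)C(C)(C)O2)cc(OC)c1
A3 | alternative 1 | 2,6-dimethoxy-4-[2-(4-methoxyphenyl)ethyl]phenyl trifluoromethanesulfonate | COc1ccc(CCc2cc(OC)c(OS(=O)(=O)C(F)(F)F)c(OC)c2)cc1
A4 | alternative 1 | 4-methoxyphenyllithium | [Li]c1ccc(OC)cc1
A5 | alternative 2 | methyl 3-[(1S,2S)-2-[(tert-butyldimethylsilyl)oxy]-1-(3,5-dimethoxyphenyl)-2-(4-methoxyphenyl)ethyl]-2,4-dihydroxy-6-[2-(4-methoxyphenyl)ethyl]benzoate | COC(=O)c1c(O)c([C@@H]([C@H](O[Si](C)(C)C(C)(C)C)c2ccc(OC)cc2)c2cc(OC)cc(OC)c2)c(O)cc1CCc1ccc(OC)cc1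
A6 | alternative 2 | (1S,2R)-1-[(tert-butyldimethylsilyl)oxy]-2-(3,5-dimethoxyphenyl)-1,8-bis(4-methoxyphenyl)oct-5-yn-4-one | COc1ccc(CCC#CC(=O)C[C@@H]([C@H](O[Si](C)(C)C(C)(C)C)c2ccc(OC)cc2)c2cc(OC)cc(OC)c2)cc1
A7 | alternative 2 | dimethyl malonate | COC(=O)CC(=O)OC
A8 | alternative 3 | methyl (2S,3R)-4-[(4-methoxyphenyl)methoxy]-2-(4-methoxyphenyl)-6-[2-(4-methoxyphenyl)ethyl]-2,3-dihydro-1-benzofuran-3-carboxylate (cis) | COc1ccc(CCc2cc(OCc4ccc(OC)cc4)c3c(c2)O[C@H](c2ccc(OC)cc2)[C@@H]3C(=O)OC)cc1
A9 | alternative 3 | methyl 2-{2,6-bis[(4-methoxyphenyl)methoxy]-4-[2-(4-methoxyphenyl)ethyl]phenyl}-2-diazoacetate | COC(=O)C(=[N+]=[N-])c1c(OCc2ccc(OC)cc2)cc(CCc2ccc(OC)cc2)cc1OCc1ccc(OC)cc1
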